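## Retrosynthetic overview

1. Feature: the C6–C10 bond is common to rings B and D, with N7 on C6 and N9 on the proline α-carbon C10. Replacing N9 by the carbonyl carbon C8 (Curtius retron) contracts ring D to the β-lactam N7–C8–C10–C6, spiro to ring C at C10 and cis-fused to ring B.
2. Guanidine ⇒ O-ethylisourea ⇒ cyclic urea. The C2/C3 bromines go onto the urea, after the radical deoxygenation.
3. Urea ring D ⇒ ring growth of the β-lactam: hydrazine cuts N7–C8, the Curtius shift carries C8 from C10 to N9, and N7 recaptures C8.
4. β-Lactam plus ring B ⇒ intramolecular Staudinger [2+2] of the ketene C10=C8=O with the imine N7(Me)=C6H on pyrrole N1, forming C6–C10 and N7–C8. A 12-silyloxy group from cis-4-hydroxy-L-proline steers the face at C10 and is then removed.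
5. Ring order: A and C are bought, B and the four-membered ring close together, D arises last. The precursor comes from hydroxyproline allyl ester, 2-trichloroacetylpyrrole, TBSCl and MeNC.

Key step: step 7

Assumption: phakellin numbering is used for all polycycles (pyrrole N1, C2–C5; C6; N7; C8; N9; C10; C11–C13; N14; C15=O on C5), and the target is taken as the free base with the (6S,10R) configuration that the SMILES string encodes. Changes of the C6 and C10 descriptors along the route come from CIP priorities only.

## Route

Step 1
Reactants: 1 cis-4-hydroxy-L-proline
Product: 2 allyl (2S,4S)-4-hydroxypyrrolidine-2-carboxylate p-toluenesulfonate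
Conditions: allyl alcohol (10 equiv), TsOH·H2O (1.2 equiv), toluene, reflux, Dean–Stark trap
Reagents that add atoms: allyl alcohol, C=CCO; p-toluenesulfonic acid, Cc1ccc(cc1)S(=O)(=O)O
Why: Fischer esterification driven by azeotropic removal of water is the standard way to amino acid allyl esters, the ammonium tosylate keeps the nitrogen out of the reaction, both stereocentres are untouched, and the allyl group is chosen because it can later be removed without hydroxide.

Step 2
Reactants: 2 allyl ester tosylate, 3 2,2,2-trichloro-1-(1H-pyrrol-2-yl)ethanone
Product: 4 allyl (2S,4S)-4-hydroxy-1-(1H-pyrrole-2-carbonyl)pyrrolidine-2-carboxylate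
Conditions: Et3N (2.2 equiv), MeCN, rt
Reagents that add atoms: none
Why: Haloform-type acyl transfer, in which the liberated secondary amine adds to the trichloromethyl ketone and the CCl3 group leaves as chloroform, is selective for the amine over the secondary alcohol and leaves the pyrrole N–H free.

Step 3
Reactants: 4 hydroxy amide
Product: 5 allyl (2S,4S)-4-(tert-butyldimethylsilyloxy)-1-(1H-pyrrole-2-carbonyl)pyrrolidine-2-carboxylate
Conditions: TBSCl (1.3 equiv), imidazole (2.5 equiv), DMF, rt
Reagents that add atoms: tert-butyldimethylsilyl chloride, C[Si](C)(Cl)C(C)(C)C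
Why: Imidazole-promoted silylation of a secondary alcohol is routine, the weakly nucleophilic acylpyrrole N–H is not silylated permanently, and the bulky ether on the ester face of the ring is the later control element.

Step 4
Reactants: 6 N-methylformamide
Product: 7 methyl isocyanide
Conditions: TsCl (1.5 equiv), quinoline (4 equiv), 75 °C, 15 mmHg, distilled into a −78 °C trap
Reagents that add atoms: none
Why: Dehydration of a monosubstituted formamide by O-sulfonylation and base-induced α-elimination is the classical isocyanide synthesis, and the volatile product leaves the mixture as it forms.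

Step 5
Reactants: 5 silyl ether, 7 methyl isocyanide
Product: 8 allyl (2S,4S)-4-(tert-butyldimethylsilyloxy)-1-{1-[(E)-(methylimino)methyl]-1H-pyrrole-2-carbonyl}pyrrolidine-2-carboxylate
Conditions: 7 (5 equiv), Cu2O (10 mol %), toluene, 55 °C, dry; filtration through basic alumina
Reagents that add atoms: none
Why: In this copper-catalysed α-addition of an N–H bond to an isocyanide (isocyanide insertion), Cu2O with MeNC metallates the acidic 2-acylpyrrole N–H, MeNC inserts into the Cu–N bond and the next N–H protonates the formimidoylcopper species to release the E-formamidine, while any epimerisation at proline C2 is harmless because that centre is erased in step 7.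

Step 6
Reactants: 8 N-imidoylpyrrole allyl ester
Product: 9 (2S,4S)-4-(tert-butyldimethylsilyloxy)-1-{1-[(E)-(methylimino)methyl]-1H-pyrrole-2-carbonyl}pyrrolidine-2-carboxylic acid (kept as its triethylammonium salt in solution and used at once)
Conditions: Pd(PPh3)4 (5 mol %), HCO2H (2 equiv), Et3N (3 equiv), dry THF, rt
Reagents that add atoms: none
Why: In this Tsuji–Trost-type deallylation zerovalent palladium ionises the allyl ester and formate reduces the allyl complex to propene with loss of CO2, so the acid is freed without hydroxide or a nucleophilic amine, either of which would attack C6 of the acyl-transfer-like N-imidoylpyrrole.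

Step 7
Reactants: 9 imidoylpyrrole acid
Product: 12 (6R,10R,12S)-12-silyloxy spiro β-lactam, via ketene 10 (not isolated), via acylamidinium enolate 11 (not isolated)
Conditions: 9 (Et3NH salt, CH2Cl2) added over 10 h to 2-chloro-1-methylpyridinium iodide (2 equiv), Et3N (5 equiv), CH2Cl2, reflux, final 2 mM
Reagents that add atoms: none
Why: Proposed new method: the pyridinium salt activates the carboxylate and Et3N removes the C10 proton together with 1-methyl-2-pyridone, so that the C10 stereocentre is erased and ketene 10 (C10=C8=O) results. In the amide rotamer with C5 syn to C10, the lone pair of the E-configured N7 lies on the side of N1 and reaches C8 in the plane of ring C from the N14 side, giving the N-acylformamidinium enolate 11 in an eight-membered ring, in which N7 is acylated and can no longer expel the pyrrole. C10 of the enolate then adds to C6, which is strongly electrophilic because the acylpyrrole N1 stabilises it poorly: for ring B this is a 6-(enolexo)-exo-trig Mannich closure, and for the lactam it is the four-atom closure of a Staudinger zwitterion with both tethered nitrogens (N14, N1) on inner positions, so it must run as a polar addition and not as the usual conrotatory motion. The closest known reactions are the intermolecular Staudinger cycloadditions of N-acylproline and 4-silyloxyproline ketenes, made with the same salt or from the acid chlorides, with imines to give spiro β-lactams, whereas an N-imidoylpyrrole as the imine and the tethered mode are new. C10 is set by the 12-silyloxy group, which shields its own face of the flat enolate so that C6 bonds anti to it and C8 stays syn (10R), and C6 is set by the two-atom C15–C5 tether, which allows only the cis fusion with N1 and N14 on the same side of the lactam (6R). The step needs intramolecular over intermolecular capture of the ketene, which slow addition at high dilution and the nearness of N7 secure, and it poses no regiochemical choice because N7 is the only nucleophilic nitrogen in 10.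

Step 8
Reactants: 12 silyloxy spiro β-lactam
Product: 13 (6R,10R,12S)-12-hydroxy spiro β-lactam
Conditions: HF·pyridine, THF, 0 °C to rt
Reagents that add atoms: none
Why: Fluoride cleavage of the silyl ether under mildly acidic conditions avoids a free alkoxide that could attack the C8 carbonyl on the same face of ring C, and the directing group is removed now so that the later lactam opening meets an unshielded carbonyl.

Step 9
Reactants: 13 hydroxy spiro β-lactam
Product: 14 12-O-(imidazol-1-ylthiocarbonyl) spiro β-lactam
Conditions: 1,1'-thiocarbonyldiimidazole (1.5 equiv), DMAP (0.1 equiv), ClCH2CH2Cl, 60 °C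
Reagents that add atoms: 1,1'-thiocarbonyldiimidazole, S=C(n1ccnc1)n1ccnc1
Why: Thioacylation of the secondary alcohol, the first half of the Barton–McCombie deoxygenation, is clean at this stage because the molecule holds no N–H and no other O–H group.

Step 10
Reactants: 14 thiocarbonylimidazolide
Product: 15 (6R,10R)-12-deoxy spiro β-lactam
Conditions: Bu3SnH (2 equiv), AIBN (0.2 equiv), toluene, 90 °C
Reagents that add atoms: none
Why: In the Barton–McCombie deoxygenation the stannyl radical adds to C=S, the C12–O bond fragments and the secondary C12 radical takes hydrogen from Bu3SnH, which removes the auxiliary stereocentre and is done before bromination because C–Br bonds would not survive.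

Step 11
Reactants: 15 deoxy spiro β-lactam
Product: 16 (6S,10R)-6-methylamino-10-carbohydrazide of the A–B–C tricycle
Conditions: N2H4·H2O (20 equiv), EtOH, 45 °C; excess hydrazine removed by co-evaporation with toluene
Reagents that add atoms: hydrazine (as hydrate), NN
Why: In this aminolysis of a strained lactam by an α-effect nucleophile, ring strain, the inductive pull of N14 on C10 and the low basicity of the leaving aminal nitrogen N7 make C8 far more electrophilic than the pyrrole-conjugated C15 amide, so only N7–C8 is cut and C6 and C10 keep their configuration.

Step 12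
Reactants: 16 hydrazide
Product: 17 (6S,10R)-acyl azide (kept as a cold toluene solution and used at once)
Conditions: t-BuONO (1.05 equiv), HCl (4 M in dioxane, 4 equiv), DMF, −25 °C; cold aq NaHCO3, extraction into toluene at 0 °C
Reagents that add atoms: tert-butyl nitrite, CC(C)(C)ON=O
Why: In this nitrosation of an acyl hydrazide to the acyl azide (Honzl–Rudinger conditions) the excess acid keeps the secondary amine N7 protonated and safe from N-nitrosation, and one equivalent of nitrite at low temperature spares the deactivated acylpyrrole.

Step 13
Reactants: 17 acyl azide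
Product: 19 (6R,10R)-cyclic urea (debromo 7-N-methylphakellstatin skeleton), via isocyanate 18 (not isolated)
Conditions: toluene, 0 to 60 °C
Reagents that add atoms: none
Why: The Curtius rearrangement moves C10 from C8 to N9 with retention, and the cis-placed N7–H adds at once to the isocyanate carbon C8 in a five-membered closure that re-forms N7–C8 and grows the former four-membered ring into ring D, while any C6 epimer formed by aminal ring–chain equilibration is funnelled into the only possible cis-fused urea.

Step 14
Reactants: 19 cyclic urea
Product: 20 (6S,10R)-2,3-dibromo cyclic urea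
Conditions: NBS (2.1 equiv), THF, 0 °C to rt, dark
Reagents that add atoms: N-bromosuccinimide, O=C1CCC(=O)N1Br
Why: In this electrophilic aromatic bromination the C5 acyl group deactivates the neighbouring C4, so substitution takes place at C3 and C2 (the 4- and 5-positions of a 2-acylpyrrole), and the neutral urea tolerates NBS better than a free guanidine would.

Step 15
Reactants: 20 dibromo urea
Product: 21 (6S,10R)-8-O-ethylisourea
Conditions: Et3OBF4 (3 equiv), NaHCO3 (solid, 5 equiv), CH2Cl2, rt
Reagents that add atoms: triethyloxonium tetrafluoroborate, CC[O+](CC)CC.F[B-](F)(F)F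
Why: A trialkyloxonium salt alkylates the urea at its oxygen, the most nucleophilic site since the C15 amide is deactivated by the dibromopyrrole, and loss of the N9 proton gives the neutral isourea C8(OEt)=N9.

Step 16
Reactants: 21 isourea
Product: 22 (−)-7-N-methyldibromophakellin
Conditions: NH3 (7 M in MeOH), NH4Cl (0.2 equiv), sealed tube, 70 °C; basic work-up
Reagents that add atoms: ammonia, N
Why: Addition–elimination of ammonia at the isourea carbon C8 replaces ethoxide and gives the more stabilised guanidine without touching C6 or C10.

## Compound list

1 | cis-4-hydroxy-L-proline, (2S,4S) | OC(=O)[C@@H]1C[C@H](O)CN1 | starting material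
2 | allyl (2S,4S)-4-hydroxypyrrolidine-2-carboxylate p-toluenesulfonate salt | C=CCOC(=O)[C@@H]1C[C@H](O)CN1.Cc1ccc(cc1)S(=O)(=O)O | intermediate
3 | 2,2,2-trichloro-1-(1H-pyrrol-2-yl)ethanone | O=C(c1ccc[nH]1)C(Cl)(Cl)Cl | starting material
4 | allyl (2S,4S)-4-hydroxy-1-(1H-pyrrole-2-carbonyl)pyrrolidine-2-carboxylate | C=CCOC(=O)[C@@H]1C[C@H](O)CN1C(=O)c1ccc[nH]1 | intermediate
5 | allyl (2S,4S)-4-(tert-butyldimethylsilyloxy)-1-(1H-pyrrole-2-carbonyl)pyrrolidine-2-carboxylate | C=CCOC(=O)[C@@H]1C[C@H](O[Si](C)(C)C(C)(C)C)CN1C(=O)c1ccc[nH]1 | intermediate
6 | N-methylformamide | CNC=O | starting material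
7 | methyl isocyanide | C[N+]#[C-] | intermediate
8 | allyl (2S,4S)-4-(tert-butyldimethylsilyloxy)-1-{1-[(E)-(methylimino)methyl]-1H-pyrrole-2-carbonyl}pyrrolidine-2-carboxylate | C=CCOC(=O)[C@@H]1C[C@H](O[Si](C)(C)C(C)(C)C)CN1C(=O)c1cccn1/C=N/C | intermediate
9 | (2S,4S)-4-(tert-butyldimethylsilyloxy)-1-{1-[(E)-(methylimino)methyl]-1H-pyrrole-2-carbonyl}pyrrolidine-2-carboxylic acid | C/N=C/n1cccc1C(=O)N1C[C@@H](O[Si](C)(C)C(C)(C)C)C[C@H]1C(=O)O | intermediate
10 | (4S)-4-silyloxy-1-acylpyrrolidin-2-ylidene ketene, C10=C8=O | C/N=C/n1cccc1C(=O)N1C[C@@H](O[Si](C)(C)C(C)(C)C)CC1=C=O | intermediate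
11 | eight-membered N-acylformamidinium enolate (N7–C8 formed, C6–C10 still open, both ring double bonds cis within the ring), (12S) | C[N+]1=Cn2cccc2C(=O)N2C[C@@H](O[Si](C)(C)C(C)(C)C)CC2=C1[O-] | intermediate
12 | (6R,10R,12S)-12-(tert-butyldimethylsilyloxy) spiro β-lactam: N7(Me)–C8(=O)–C10–C6 ring spiro to ring C at C10, cis-fused to ring B, silyloxy cis to C8 and trans to C6 | CN1C(=O)[C@]23C[C@H](O[Si](C)(C)C(C)(C)C)CN2C(=O)c2cccn2[C@H]13 | intermediate
13 | (6R,10R,12S)-12-hydroxy spiro β-lactam | CN1C(=O)[C@]23C[C@H](O)CN2C(=O)c2cccn2[C@H]13 | intermediate
14 | (6R,10R,12S)-12-O-(imidazol-1-ylthiocarbonyl) spiro β-lactam | CN1C(=O)[C@]23C[C@H](OC(=S)n4ccnc4)CN2C(=O)c2cccn2[C@H]13 | intermediate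
15 | (6R,10R)-12-deoxy spiro β-lactam | CN1C(=O)[C@]23CCCN2C(=O)c2cccn2[C@H]13 | intermediate
16 | (6S,10R)-tricyclic hydrazide: NHMe on C6, C(=O)NHNH2 on C10, cis | CN[C@H]1n2cccc2C(=O)N2CCC[C@]12C(=O)NN | intermediate
17 | (6S,10R)-tricyclic acyl azide | CN[C@H]1n2cccc2C(=O)N2CCC[C@]12C(=O)N=[N+]=[N-] | intermediate
18 | (6S,10S)-tricyclic C10 isocyanate (same spatial arrangement as 17) | CN[C@H]1n2cccc2C(=O)N2CCC[C@]12N=C=O | intermediate
19 | (6R,10R)-tetracyclic urea, debromo 7-N-methylphakellstatin skeleton | CN1C(=O)N[C@]23CCCN2C(=O)c2cccn2[C@H]13 | intermediate
20 | (6S,10R)-2,3-dibromo tetracyclic urea | CN1C(=O)N[C@]23CCCN2C(=O)c2cc(Br)c(Br)n2[C@H]13 | intermediate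
21 | (6S,10R)-2,3-dibromo-8-ethoxy isourea | CN1C(OCC)=N[C@]23CCCN2C(=O)c2cc(Br)c(Br)n2[C@H]13 | intermediate
22 | (−)-7-N-methyldibromophakellin, (6S,10R) | CN1C(N)=N[C@]23CCCN2C(=O)c2cc(Br)c(Br)n2[C@H]13 | target

## Step count and risks

Total step count: 16 (15 in the main line plus the preparation of methyl isocyanide).
Longest linear sequence: 15 steps (steps 1–3 and 5–16, from 1 to 22).

### Step 7 (bears the label)

- The eight-membered zwitterion may form but fail to close. The tether holds both N14 and N1 on the inner positions, so the usual conrotatory motion would lead to a trans fusion that the tether forbids.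
- The zwitterion may then revert, acylate intermolecularly and oligomerise, or hydrolyse on work-up.
- The ketene may also rest as its mesoionic valence isomer in the unproductive amide rotamer.
- Shielding by a 1,3-related silyloxy group may give poor facial selectivity.

The fallback sets out from 5 and returns at 12. It builds the same bonds one at a time by known reactions.

- Ester 5 is doubly deprotonated with LiN(SiMe3)2 (2.2 equiv, THF, −78 °C) and treated with monomeric formaldehyde. Aldol addition anti to the silyloxy group should give allyl (2R,4S)-2-(hydroxymethyl)-4-silyloxy-1-(pyrrole-2-carbonyl)pyrrolidine-2-carboxylate F1.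
- Dess–Martin oxidation gives the aldehyde, which pyrrole N1–H traps as the ring-B carbinolamine F2 (C6 epimers).
- Methylamine with MgSO4 in THF exchanges the hydroxyl group through the open imine and gives the C6 methylamino aminal ester F3.
- t-BuMgCl (Breckpot cyclisation of a β-amino ester) closes N7–C8 to 12. Only the C6 epimer with N7 cis to the ester can close, and the epimers interconvert by ring–chain equilibrium.

### Step 11

- Opening of a hindered N-alkyl lactam may be slow.
- At the temperature then needed, the freed C6 aminal may ionise and be captured by the hydrazide nitrogen, with loss of methylamine.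

The fallback sets out from 15 and returns at 17. It avoids a second nucleophilic nitrogen.

- The lactam is hydrolysed with LiOH in aqueous THF at 50 °C and neutralised to the zwitterionic (6S,10R)-6-methylamino-10-carboxylic acid F4, in which protonated N7 stabilises the aminal.
- Diphenylphosphoryl azide with Et3N in toluene–DMF transfers azide to the carboxylate and gives 17, which is heated on as in step 13.
- Re-closure of the activated acid to 15 would only return starting material.

### Step 5

- The weakly nucleophilic acylpyrrole N–H may not be metallated, or insertion may be slow.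
- The isocyanide may polymerise on copper.
- The moisture-sensitive product may hydrolyse during isolation.

The fallback sets out from 5 (with 7) and returns at 8. It replaces catalytic insertion by addition–elimination on a preformed imidoyl-transfer reagent.

- Benzotriazole, a much more acidic azole, adds to 7 without metal to give 1-[(E)-(methylimino)methyl]-1H-benzotriazole F5.
- The sodium salt of 5 (NaH, THF, 0 °C) displaces the far better leaving benzotriazolide from F5 to give 8.

## Further compounds

F1 | step 7 | allyl (2R,4S)-4-(tert-butyldimethylsilyloxy)-2-(hydroxymethyl)-1-(1H-pyrrole-2-carbonyl)pyrrolidine-2-carboxylate | C=CCOC(=O)[C@]1(CO)C[C@H](O[Si](C)(C)C(C)(C)C)CN1C(=O)c1ccc[nH]1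
F2 | step 7 | (10R,12S)-ring-B carbinolamine, 6-hydroxy (C6 epimers), allyl ester on C10 | OC1n2cccc2C(=O)N2C[C@@H](O[Si](C)(C)C(C)(C)C)C[C@]12C(=O)OCC=C
F3 | step 7 | (6S,10R,12S)-6-methylamino aminal, allyl ester on C10 | CN[C@H]1n2cccc2C(=O)N2C[C@@H](O[Si](C)(C)C(C)(C)C)C[C@]12C(=O)OCC=C
F4 | step 11 | (6S,10R)-6-methylamino-10-carboxylic acid of the A–B–C tricycle | CN[C@H]1n2cccc2C(=O)N2CCC[C@]12C(=O)O
F5 | step 5 | 1-[(E)-(methylimino)methyl]-1H-benzotriazole | C/N=C/n1nnc2ccccc12
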